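**Strategy.** The quinone is not carried through the synthesis: the 2-methyl-5-alkyl-1,4-benzoquinone ring is assembled last by a Dötz [3+2+1] benzannulation, followed in the same flask by ceric oxidation. The step exploits the ring pattern: C1 (carbonyl) is the carbene carbon and C2(CH3)=C3H the isopropenyl group of a Fischer chromium carbene, C4 (carbonyl) is a CO ligand, and C5(side chain)=C6H is a terminal alkyne, whose steric bias places methyl and chain para. The precursor is therefore an open-chain hydroxy acetate ending in a skipped enyne. Its (R)-acetoxy/(S)-carbinol pair comes from Sharpless epoxidation of a farnesyl-derived allylic alcohol, prenylation and invertive epoxide hydrolysis.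

Key step: step 12

Remark on the chemistry: the sulfonyl-bearing carbon made in step 6 forms as both epimers and is left undefined in the SMILES of 12 and 13; step 8 removes it. Side-chain atoms are numbered C1′–C16′ outward from the ring.

Step 1
Reactants: 1 1-bromo-3-methylbut-2-ene; 2 sodium benzenesulfinate
Product: 3 (3-methylbut-2-en-1-yl) phenyl sulfone
Conditions: DMF, rt
Reagents that add atoms: none
Why: SN2 S-alkylation of the ambident sulfinate by the primary allylic bromide should give the allylic sulfone that later serves as the prenyl carbanion.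

Step 2
Reactants: 4 (2E,6E)-farnesyl bromide; 5 ethynyltrimethylsilane
Product: 7 trimethyl[(4E,8E)-5,9,13-trimethyltetradeca-4,8,12-trien-1-yn-1-yl]silane, via alkynylmagnesium bromide 6 (not isolated)
Conditions: 5, EtMgBr, THF, 0 °C to rt; then 4, CuBr·SMe2 (10 mol %), 0 to 40 °C
Reagents that add atoms: none
Why: Copper-catalysed cross-coupling of an alkynyl Grignard reagent with a primary allylic bromide should occur at the unhindered α-carbon (SN2) and give the skipped enyne with both E alkenes untouched.

Step 3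
Reactants: 7 silylated trienyne
Product: 8 (2E,6E,10E)-2,6,10-trimethyl-14-(trimethylsilyl)tetradeca-2,6,10-trien-13-yn-1-ol
Conditions: SeO2 (0.3 equiv), t-BuOOH (3 equiv), salicylic acid (10 mol %), CH2Cl2, rt
Reagents that add atoms: tert-butyl hydroperoxide, CC(C)(C)OO
Why: Catalytic selenium dioxide allylic oxidation (ene reaction then [2,3]-sigmatropic shift, Riley oxidation) should be selective for the E-methyl group of the terminal, most accessible trisubstituted alkene, which fixes the 2E geometry of the new allylic alcohol.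

Step 4
Reactants: 8 allylic alcohol
Product: 9 [(2R,3R)-3-[(3E,7E)-3,7-dimethyl-11-(trimethylsilyl)undeca-3,7-dien-10-yn-1-yl]-2-methyloxiran-2-yl]methanol
Conditions: Ti(OiPr)4 (10 mol %), D-(−)-diethyl tartrate (12 mol %), t-BuOOH (2 equiv), 4 Å MS, CH2Cl2, −20 °C
Reagents that add atoms: tert-butyl hydroperoxide, CC(C)(C)OO
Why: Sharpless asymmetric epoxidation should epoxidise only the alkene of the titanium-bound allylic alcohol, the E geometry giving the trans oxirane and the D-(−)-tartrate ligand setting both new centres as 2R,3R by reagent control.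

Step 5
Reactants: 9 epoxy alcohol
Product: 10 [(2R,3R)-3-[(3E,7E)-3,7-dimethyl-11-(trimethylsilyl)undeca-3,7-dien-10-yn-1-yl]-2-methyloxiran-2-yl]methyl trifluoromethanesulfonate
Conditions: Tf2O, 2,6-lutidine, CH2Cl2, −78 °C; crude product used at once
Reagents that add atoms: trifluoromethanesulfonic anhydride, O=S(=O)(OS(=O)(=O)C(F)(F)F)C(F)(F)F
Why: O-Sulfonylation of the primary alcohol with a hindered base should give the epoxy triflate, whose leaving group makes the carbon next to the fully substituted oxirane carbon reactive towards SN2 at −78 °C.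

Step 6
Reactants: 3 prenyl phenyl sulfone; 10 epoxy triflate
Product: 12 (2R,3R)-3-[(3E,7E)-3,7-dimethyl-11-(trimethylsilyl)undeca-3,7-dien-10-yn-1-yl]-2-methyl-2-[4-methyl-2-(phenylsulfonyl)pent-3-en-1-yl]oxirane, via lithiated sulfone 11 (not isolated)
Conditions: 3 (2 equiv), n-BuLi (2 equiv), THF–DMPU, −78 °C; then 10, −78 °C; NH4Cl at −78 °C
Reagents that add atoms: none
Why: α-Alkylation of a lithiated allylic sulfone should displace the primary triflate faster than the soft carbanion opens the hindered trisubstituted oxirane, and it reacts at the sulfonyl-bearing carbon so that the prenyl unit is attached head-on (C12′–C13′ bond), the new sulfonyl-bearing centre being formed without control.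

Step 7
Reactants: 12 epoxy sulfone
Product: 13 (6S,7R,10E,14E)-2,6,10,14-tetramethyl-4-(phenylsulfonyl)-18-(trimethylsilyl)octadeca-2,10,14-trien-17-yne-6,7-diol
Conditions: HClO4 (cat.), THF–H2O, 0 °C
Reagents that add atoms: water, O
Why: Acid-catalysed epoxide hydrolysis (borderline A-2 mechanism) should bring water in at the tertiary oxirane carbon anti to the breaking C–O bond, which inverts the methyl-bearing centre (R to S) and leaves the secondary carbinol centre R, so the stereodiad of the target follows from the epoxide of step 4.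

Step 8
Reactants: 13 diol sulfone
Product: 14 (6S,7R,10E,14E)-2,6,10,14-tetramethyl-18-(trimethylsilyl)octadeca-2,10,14-trien-17-yne-6,7-diol
Conditions: PdCl2(dppp) (5 mol %), LiBHEt3 (5 equiv), THF, 0 °C to rt
Reagents that add atoms: none
Why: Palladium-catalysed reductive desulfonylation of an allylic sulfone (π-allylpalladium reduced by hydride) should deliver hydride to the less hindered terminus that bore sulfur, keeping the isopropylidene alkene in place while the hydroxyls are masked in situ as lithium alkoxyborates and the silylalkyne stays inert.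

Step 9
Reactants: 14 silylated diol
Product: 15 (6S,7R,10E,14E)-2,6,10,14-tetramethyloctadeca-2,10,14-trien-17-yne-6,7-diol
Conditions: K2CO3 (cat.), MeOH, rt
Reagents that add atoms: none
Why: Methoxide-mediated protodesilylation of the alkynylsilane should free the terminal alkyne under conditions too mild to isomerise the skipped enyne.

Step 10
Reactants: 15 diol alkyne
Product: 16 (6S,7R,10E,14E)-6-hydroxy-2,6,10,14-tetramethyloctadeca-2,10,14-trien-17-yn-7-yl acetate
Conditions: Ac2O (1.2 equiv), pyridine, DMAP (5 mol %), CH2Cl2, 0 °C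
Reagents that add atoms: acetic anhydride, CC(=O)OC(C)=O
Why: DMAP-catalysed O-acylation should be chemoselective for the secondary hydroxyl over the hindered tertiary one and does not touch the configuration of the carbinol carbon.

Step 11
Reactants: 17 2-bromopropene; 18 hexacarbonylchromium
Product: 21 pentacarbonyl[methoxy(prop-1-en-2-yl)methylidene]chromium, via isopropenyllithium 19 (not isolated), via lithium acylchromate 20 (not isolated)
Conditions: 17, Li (2.2 equiv), Et2O, 0 °C; then 18, Et2O, 0 °C to rt; then Me3OBF4, CH2Cl2–H2O, 0 °C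
Reagents that add atoms: trimethyloxonium tetrafluoroborate, C[O+](C)C.F[B-](F)(F)F
Why: Fischer carbene synthesis, in which the alkenyllithium adds to a CO ligand of Cr(CO)6 and the resulting acylchromate is O-methylated by the oxonium salt.

Step 12
Reactants: 16 hydroxy acetate alkyne; 21 isopropenyl(methoxy)carbene complex
Product: 23 Chabrolobenzoquinone H, via chromium-bound methoxyphenol 22 (not isolated)
Conditions: 21 (1.3 equiv), THF (0.05 M), 50 °C, Ar; then (NH4)2Ce(NO3)6 (6 equiv), MeCN–H2O, 0 °C
Reagents that add atoms: water, O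
Why: Thermal loss of CO from 21 should let the terminal alkyne of 16 coordinate and insert into the Cr=C bond with its CH end bonded to the carbene carbon, after which CO insertion gives a chromium-bound dienylketene that closes and tautomerises to the 4-methoxyphenol complex 22; ceric ion then strips the metal and oxidises the hydroquinone monomethyl ether through a quinone hemiketal, expelling methanol and taking the C1 oxygen from water. The closest known reaction type is the Dötz benzannulation of alkenyl(alkoxy)carbene chromium complexes with terminal alkynes, followed by oxidative work-up to the quinone. The single ring closes by 6π electrocyclisation of the dienylketene (formal [3+2+1]), the last bond formed joining the CO-derived C4 to the isopropenyl methylene carbon C3. No stereocentre is created, and the C10′/C11′ diad lies far from the reacting alkyne and cannot epimerise under neutral thermal or brief ceric conditions. The step needs regioselective alkyne insertion (chain next to the CO-derived carbon, giving the 2,5- and not the 2,6-pattern), which the H versus CH2R size difference of a terminal alkyne secures, and chemoselectivity, which the unreactive trisubstituted alkenes and the acetate (no free 1,2-diol for ceric glycol cleavage) secure.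

**Compound list**

1 | 1-bromo-3-methylbut-2-ene | CC(C)=CCBr | starting material
2 | sodium benzenesulfinate | [Na+].[O-]S(=O)c1ccccc1 | starting material
3 | (3-methylbut-2-en-1-yl) phenyl sulfone | CC(C)=CCS(=O)(=O)c1ccccc1 | intermediate
4 | (2E,6E)-1-bromo-3,7,11-trimethyldodeca-2,6,10-triene (farnesyl bromide) | BrC/C=C(\C)CC/C=C(\C)CCC=C(C)C | starting material
5 | ethynyltrimethylsilane | C[Si](C)(C)C#C | starting material
6 | [(trimethylsilyl)ethynyl]magnesium bromide | C[Si](C)(C)C#C[Mg]Br | intermediate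
7 | trimethyl[(4E,8E)-5,9,13-trimethyltetradeca-4,8,12-trien-1-yn-1-yl]silane | CC(C)=CCC/C(C)=C/CC/C(C)=C/CC#C[Si](C)(C)C | intermediate
8 | (2E,6E,10E)-2,6,10-trimethyl-14-(trimethylsilyl)tetradeca-2,6,10-trien-13-yn-1-ol | OC/C(C)=C/CC/C(C)=C/CC/C(C)=C/CC#C[Si](C)(C)C | intermediate
9 | [(2R,3R)-3-[(3E,7E)-3,7-dimethyl-11-(trimethylsilyl)undeca-3,7-dien-10-yn-1-yl]-2-methyloxiran-2-yl]methanol | OC[C@@]1(C)O[C@@H]1CC/C(C)=C/CC/C(C)=C/CC#C[Si](C)(C)C | intermediate
10 | [(2R,3R)-3-[(3E,7E)-3,7-dimethyl-11-(trimethylsilyl)undeca-3,7-dien-10-yn-1-yl]-2-methyloxiran-2-yl]methyl trifluoromethanesulfonate | FC(F)(F)S(=O)(=O)OC[C@@]1(C)O[C@@H]1CC/C(C)=C/CC/C(C)=C/CC#C[Si](C)(C)C | intermediate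
11 | [3-methyl-1-(phenylsulfonyl)but-2-en-1-yl]lithium | [Li]C(C=C(C)C)S(=O)(=O)c1ccccc1 | intermediate
12 | (2R,3R)-3-[(3E,7E)-3,7-dimethyl-11-(trimethylsilyl)undeca-3,7-dien-10-yn-1-yl]-2-methyl-2-[4-methyl-2-(phenylsulfonyl)pent-3-en-1-yl]oxirane (both epimers at the sulfonyl carbon) | CC(C)=CC(C[C@@]1(C)O[C@@H]1CC/C(C)=C/CC/C(C)=C/CC#C[Si](C)(C)C)S(=O)(=O)c1ccccc1 | intermediate
13 | (6S,7R,10E,14E)-2,6,10,14-tetramethyl-4-(phenylsulfonyl)-18-(trimethylsilyl)octadeca-2,10,14-trien-17-yne-6,7-diol (both epimers at C4) | O[C@H](CC/C(C)=C/CC/C(C)=C/CC#C[Si](C)(C)C)[C@@](C)(O)CC(C=C(C)C)S(=O)(=O)c1ccccc1 | intermediate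
14 | (6S,7R,10E,14E)-2,6,10,14-tetramethyl-18-(trimethylsilyl)octadeca-2,10,14-trien-17-yne-6,7-diol | O[C@H](CC/C(C)=C/CC/C(C)=C/CC#C[Si](C)(C)C)[C@@](C)(O)CCC=C(C)C | intermediate
15 | (6S,7R,10E,14E)-2,6,10,14-tetramethyloctadeca-2,10,14-trien-17-yne-6,7-diol | O[C@H](CC/C(C)=C/CC/C(C)=C/CC#C)[C@@](C)(O)CCC=C(C)C | intermediate
16 | (6S,7R,10E,14E)-6-hydroxy-2,6,10,14-tetramethyloctadeca-2,10,14-trien-17-yn-7-yl acetate | CC(=O)O[C@H](CC/C(C)=C/CC/C(C)=C/CC#C)[C@@](C)(O)CCC=C(C)C | intermediate
17 | 2-bromopropene | CC(Br)=C | starting material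
18 | hexacarbonylchromium | O=C=[Cr](=C=O)(=C=O)(=C=O)(=C=O)=C=O | starting material
19 | isopropenyllithium | [Li]C(C)=C | intermediate
20 | lithium pentacarbonyl(2-methylprop-2-enoyl)chromate | [Li+].[O-]C(C(C)=C)=[Cr](=C=O)(=C=O)(=C=O)(=C=O)=C=O | intermediate
21 | pentacarbonyl[methoxy(prop-1-en-2-yl)methylidene]chromium | COC(C(C)=C)=[Cr](=C=O)(=C=O)(=C=O)(=C=O)=C=O | intermediate
22 | tricarbonylchromium η6-complex of (6S,7R,10E,14E)-6-hydroxy-16-(2-hydroxy-5-methoxy-4-methylphenyl)-2,6,10,14-tetramethylhexadeca-2,10,14-trien-7-yl acetate | CC(=O)O[C@H](CC/C(C)=C/CC/C(C)=C/Cc1cc(OC)c(C)cc1O)[C@@](C)(O)CCC=C(C)C.O=C=[Cr](=C=O)=C=O | intermediate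
23 | Chabrolobenzoquinone H, (6S,7R,10E,14E)-6-hydroxy-2,6,10,14-tetramethyl-16-(4-methyl-3,6-dioxocyclohexa-1,4-dien-1-yl)hexadeca-2,10,14-trien-7-yl acetate | CC(=O)O[C@H](CC/C(C)=C/CC/C(C)=C/CC1=CC(=O)C(C)=CC1=O)[C@@](C)(O)CCC=C(C)C | target

**Step count and risks**

Total steps: 12. Longest linear sequence: 10 steps (steps 2 to 10 and step 12, from farnesyl bromide).

The three steps most likely to fail:

1. Step 12 (benzannulation and oxidation). The vinylcarbene and vinylketene intermediates may be diverted into cyclobutenone or furan products or take up a second alkyne, the free tertiary hydroxyl may intercept the ketene, or ceric ion may over-oxidise the chain. The fallback still closes the ring last, now by strain-release ring expansion of a cyclobutenone, and sets out from diol 15.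
   - Diol 15 is protected as the acetonide F1 (2,2-dimethoxypropane, PPTS).
   - Commercial diisopropyl squarate is reduced with LiAlH(O-t-Bu)3 to the hydroxycyclobutenone F2, which catalytic HCl should convert into the semisquarate F3.
   - The lithium acetylide of F1 (n-BuLi, THF, −78 °C) should add to the ketone carbonyl of F3, not the vinylogous ester carbonyl, to give the alkynyl hydroxy cyclobutenone F4.
   - MeLi then adds to the remaining carbonyl to give the cyclobutene diol F5, and mild acid (PPTS, wet CH2Cl2) should hydrolyse the enol ether with 1,3-carbonyl transposition to the 3-methylcyclobutenone F6.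
   - Heating F6 in toluene at 110 °C should cause 4π ring opening to an alkynyl vinylketene, ring closure and hydrogen transfer (Moore rearrangement) to the quinone acetonide F7, in which the two alkyne carbons have become C5 and C6.
   - Aqueous acetic acid should give the quinone diol F8, and selective acetylation of its secondary hydroxyl (Ac2O, pyridine, 0 °C) comes back to the route at 23.

2. Step 6 (alkylation with the epoxy triflate). The triflate may decompose by ionisation or elimination before the C–C bond forms, or proton transfer to the excess carbanion may lead to intramolecular opening of the oxirane. The fallback replaces sulfone alkylation and desulfonylation by allylation and cross-metathesis, and sets out from epoxy alcohol 9.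
   - Appel-type iodination (I2, PPh3, imidazole) should give the isolable epoxy iodide F9.
   - Allylmagnesium bromide with catalytic CuI at −30 °C should displace iodide to give the butenyl epoxide F10.
   - Cross-metathesis with 2-methyl-2-butene (second-generation Grubbs catalyst) should install the isopropylidene end in the prenyl epoxide F11, the silylated alkyne being a poor metathesis partner.
   - Acid hydrolysis under the conditions of step 7 then comes back to the route at 14, so steps 7 and 8 are bypassed.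

3. Step 7 (epoxide hydrolysis). The tertiary centre may lose stereochemical fidelity through an open carbocation, water may attack the secondary carbon (which gives the mirror-image diad), or the cation may be trapped by the neighbouring alkene. The fallback delivers the oxygen intramolecularly and sets out from epoxy alcohol 9.
   - Phenyl isocyanate and pyridine give the phenylcarbamate F12.
   - BF3·OEt2 at −20 °C followed by aqueous acid should deliver the carbamate carbonyl oxygen 5-exo to the tertiary oxirane carbon with inversion, the tether fixing the regiochemistry, to give the cyclic carbonate F13.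
   - LiAlH4 cleaves the carbonate to the triol F14.
   - Selective sulfonylation of the primary hydroxyl (TsCl, Et3N, catalytic Bu2SnO) gives the tosylate F15, and NaH closes the 2,2-disubstituted terminal epoxide F16.
   - Lithiated sulfone 11 (3 equiv) should open F16 at its CH2 carbon, which comes back to the route at 13.

Further compounds

F1 | step 12 | (4R,5S)-4-[(3E,7E)-3,7-dimethylundeca-3,7-dien-10-yn-1-yl]-2,2,5-trimethyl-5-(4-methylpent-3-en-1-yl)-1,3-dioxolane | CC1(C)O[C@H](CC/C(C)=C/CC/C(C)=C/CC#C)[C@](C)(CCC=C(C)C)O1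
F2 | step 12 | 4-hydroxy-2,3-di(propan-2-yloxy)cyclobut-2-en-1-one | O=C1C(OC(C)C)=C(OC(C)C)C1O
F3 | step 12 | 3-(propan-2-yloxy)cyclobut-3-ene-1,2-dione | O=C1C=C(OC(C)C)C1=O
F4 | step 12 | 4-hydroxy-4-{(4E,8E)-5,9-dimethyl-11-[(4R,5S)-2,2,5-trimethyl-5-(4-methylpent-3-en-1-yl)-1,3-dioxolan-4-yl]undeca-4,8-dien-1-yn-1-yl}-3-(propan-2-yloxy)cyclobut-2-en-1-one (both epimers at C4) | CC1(C)O[C@H](CC/C(C)=C/CC/C(C)=C/CC#CC2(O)C(=O)C=C2OC(C)C)[C@](C)(CCC=C(C)C)O1
F5 | step 12 | 1-methyl-2-{(4E,8E)-5,9-dimethyl-11-[(4R,5S)-2,2,5-trimethyl-5-(4-methylpent-3-en-1-yl)-1,3-dioxolan-4-yl]undeca-4,8-dien-1-yn-1-yl}-3-(propan-2-yloxy)cyclobut-3-ene-1,2-diol (mixture of ring stereoisomers) | CC1(C)O[C@H](CC/C(C)=C/CC/C(C)=C/CC#CC2(O)C(C)(O)C=C2OC(C)C)[C@](C)(CCC=C(C)C)O1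
F6 | step 12 | 4-hydroxy-3-methyl-4-{(4E,8E)-5,9-dimethyl-11-[(4R,5S)-2,2,5-trimethyl-5-(4-methylpent-3-en-1-yl)-1,3-dioxolan-4-yl]undeca-4,8-dien-1-yn-1-yl}cyclobut-2-en-1-one (both epimers at C4) | CC1(C)O[C@H](CC/C(C)=C/CC/C(C)=C/CC#CC2(O)C(C)=CC2=O)[C@](C)(CCC=C(C)C)O1
F7 | step 12 | 2-{(2E,6E)-3,7-dimethyl-9-[(4R,5S)-2,2,5-trimethyl-5-(4-methylpent-3-en-1-yl)-1,3-dioxolan-4-yl]nona-2,6-dien-1-yl}-5-methylcyclohexa-2,5-diene-1,4-dione | CC1(C)O[C@H](CC/C(C)=C/CC/C(C)=C/CC2=CC(=O)C(C)=CC2=O)[C@](C)(CCC=C(C)C)O1
F8 | step 12 | 2-[(2E,6E,10R,11S)-10,11-dihydroxy-3,7,11,15-tetramethylhexadeca-2,6,14-trien-1-yl]-5-methylcyclohexa-2,5-diene-1,4-dione | O[C@H](CC/C(C)=C/CC/C(C)=C/CC1=CC(=O)C(C)=CC1=O)[C@@](C)(O)CCC=C(C)C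
F9 | step 6 | (2S,3R)-3-[(3E,7E)-3,7-dimethyl-11-(trimethylsilyl)undeca-3,7-dien-10-yn-1-yl]-2-(iodomethyl)-2-methyloxirane | IC[C@@]1(C)O[C@@H]1CC/C(C)=C/CC/C(C)=C/CC#C[Si](C)(C)C
F10 | step 6 | (2R,3R)-2-(but-3-en-1-yl)-3-[(3E,7E)-3,7-dimethyl-11-(trimethylsilyl)undeca-3,7-dien-10-yn-1-yl]-2-methyloxirane | C=CCC[C@@]1(C)O[C@@H]1CC/C(C)=C/CC/C(C)=C/CC#C[Si](C)(C)C
F11 | step 6 | (2R,3R)-3-[(3E,7E)-3,7-dimethyl-11-(trimethylsilyl)undeca-3,7-dien-10-yn-1-yl]-2-methyl-2-(4-methylpent-3-en-1-yl)oxirane | CC(C)=CCC[C@@]1(C)O[C@@H]1CC/C(C)=C/CC/C(C)=C/CC#C[Si](C)(C)C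
F12 | step 7 | [(2R,3R)-3-[(3E,7E)-3,7-dimethyl-11-(trimethylsilyl)undeca-3,7-dien-10-yn-1-yl]-2-methyloxiran-2-yl]methyl N-phenylcarbamate | O=C(Nc1ccccc1)OC[C@@]1(C)O[C@@H]1CC/C(C)=C/CC/C(C)=C/CC#C[Si](C)(C)C
F13 | step 7 | (4S)-4-[(1R,4E,8E)-1-hydroxy-4,8-dimethyl-12-(trimethylsilyl)dodeca-4,8-dien-11-yn-1-yl]-4-methyl-1,3-dioxolan-2-one | O[C@H](CC/C(C)=C/CC/C(C)=C/CC#C[Si](C)(C)C)[C@@]1(C)OC(=O)OC1
F14 | step 7 | (2S,3R,6E,10E)-2,6,10-trimethyl-14-(trimethylsilyl)tetradeca-6,10-dien-13-yne-1,2,3-triol | O[C@H](CC/C(C)=C/CC/C(C)=C/CC#C[Si](C)(C)C)[C@@](C)(O)CO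
F15 | step 7 | (2S,3R,6E,10E)-2,3-dihydroxy-2,6,10-trimethyl-14-(trimethylsilyl)tetradeca-6,10-dien-13-yn-1-yl 4-methylbenzenesulfonate | O[C@H](CC/C(C)=C/CC/C(C)=C/CC#C[Si](C)(C)C)[C@@](C)(O)COS(=O)(=O)c1ccc(C)cc1
F16 | step 7 | (1R,4E,8E)-4,8-dimethyl-1-[(2S)-2-methyloxiran-2-yl]-12-(trimethylsilyl)dodeca-4,8-dien-11-yn-1-ol | O[C@H](CC/C(C)=C/CC/C(C)=C/CC#C[Si](C)(C)C)[C@@]1(C)OC1
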